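**Retrosynthetic overview**

1. Esters last: the C6 senecioate by acylation after enolate hydroxylation (trans to the side chain and the epoxide); the C8 angelate by acylation of an (S)-allylic alcohol.
2. C8–C9 bond: catalyst-controlled allylboration of a 2-substituted acrolein, then cross-metathesis to the prenyl terminus.
3. Key step, replacing the usual separate C8 oxidation and ketone reduction / hydroxyl-directed epoxidation / re-oxidation: a singlet-oxygen ene reaction puts one O2 on the isopropenyl group, and the resulting C8 hydroperoxide then epoxidises the ring enone intramolecularly. The tether forces the epoxide onto the face of the side chain (the diastereomer that alkaline peroxide does not give) and leaves the C8 hydroxyl.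
4. Ring order: the six-membered ring and its C5 stereocentre are bought as (R)-carvone; the oxirane (step 2) is the only ring formed.

Locants used in the text: ring C1 (C=O), C2/C3 (epoxide, C2 bears CH3), C5 (bears the side chain), C6 (CH–O); side chain C7 (the =CH2-bearing carbon), C8 (carbinol), C9 (CH2), C10=C11.

Assumption: the facial sense of the phosphoric acid in step 4 is taken by analogy with aryl and alkenyl aldehydes (to be confirmed by Mosher analysis of 7; the enantiomeric acid is used if it is reversed); small commercial reagents that deliver atoms are listed as reagents, so (R)-carvone is the only numbered starting material.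

**Step 1**
Reactants: 1 (R)-carvone
Product: 2 (5R)-5-(3-hydroperoxyprop-1-en-2-yl)-2-methylcyclohex-2-en-1-one
Conditions: O2 (1 atm), 5,10,15,20-tetraphenylporphyrin (0.5 mol %), white LED (> 420 nm), CH2Cl2 (0.5 M), 0 °C
Reagents that add atoms: dioxygen, O=O
Why: Schenck ene reaction of singlet oxygen at the isopropenyl group, the only electron-rich alkene (the s-trans enone is inert): oxygen bonds to the terminal CH2 and a methyl hydrogen is abstracted (the ring methine C–H cannot align with the π system), so a primary allylic hydroperoxide forms with the 1,1-disubstituted alkene regenerated and C5 untouched; the low rate of this alkene class is offset by the high substrate concentration.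

**Step 2**
Reactants: 2 (5R)-5-(3-hydroperoxyprop-1-en-2-yl)-2-methylcyclohex-2-en-1-one
Product: 4 (1S,4R,6S)-4-(3-hydroxyprop-1-en-2-yl)-1-methyl-7-oxabicyclo[4.1.0]heptan-2-one, via bridged peroxy enolate 3 (not isolated)
Conditions: 1,8-diazabicyclo[5.4.0]undec-7-ene (DBU, 0.2 equiv), CH2Cl2 (0.005 M, 2 added by syringe pump), 0 °C to rt
Reagents that add atoms: none
Why: Proposed new method: a tethered Weitz–Scheffer epoxidation in which the hydroperoxide anion can reach C3 of the enone only on the face carrying the C5 side chain (seven-membered peroxy-Michael closure through the conformer with the side chain axial), after which the enolate carbon C2 displaces the internal alkoxide at the C3-bound oxygen (O–O bond antiperiplanar to C2), so the epoxide is set cis to the side chain and the second oxygen remains as the C8 hydroxyl; the closest known reaction types are the DBU/alkyl hydroperoxide epoxidation of enones and the intramolecular hydroperoxide conjugate additions that give bridged 1,2-dioxanes from carvone-type enones.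

**Step 3**
Reactants: 4 (1S,4R,6S)-4-(3-hydroxyprop-1-en-2-yl)-1-methyl-7-oxabicyclo[4.1.0]heptan-2-one
Product: 5 (1S,4R,6S)-1-methyl-4-(3-oxoprop-1-en-2-yl)-7-oxabicyclo[4.1.0]heptan-2-one
Conditions: 2,2,6,6-tetramethylpiperidin-1-oxyl (TEMPO, 10 mol %), PhI(OAc)2 (1.1 equiv), CH2Cl2, rt
Reagents that add atoms: none
Why: Oxoammonium (TEMPO/PhI(OAc)2) oxidation of a primary allylic alcohol stops at the enal and leaves the epoxy ketone and the 1,1-disubstituted alkene alone; no stereocentre is affected.

**Step 4**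
Reactants: 5 (1S,4R,6S)-1-methyl-4-(3-oxoprop-1-en-2-yl)-7-oxabicyclo[4.1.0]heptan-2-one
Product: 7 (1S,4R,6S)-4-[(3S)-3-hydroxyhexa-1,5-dien-2-yl]-1-methyl-7-oxabicyclo[4.1.0]heptan-2-one, via pinacol borate ester 6 (not isolated)
Conditions: allylB(pin) (1.3 equiv), (S)-3,3′-bis(2,4,6-triisopropylphenyl)-1,1′-binaphthyl-2,2′-diyl hydrogen phosphate ((S)-TRIP, 5 mol %), toluene, −30 °C; H2O work-up
Reagents that add atoms: allylboronic acid pinacol ester, C=CCB1OC(C)(C)C(C)(C)O1
Why: Chiral phosphoric acid-catalysed allylboration through a closed chair transition state, in which the catalyst and not the remote ring stereocentres selects the aldehyde face ((S)-acid, Si-face attack, giving the (S)-carbinol); the pinacol boronate does not add to the hindered ketone at −30 °C.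

**Step 5**
Reactants: 7 (1S,4R,6S)-4-[(3S)-3-hydroxyhexa-1,5-dien-2-yl]-1-methyl-7-oxabicyclo[4.1.0]heptan-2-one
Product: 8 (1S,4R,6S)-4-[(3S)-3-hydroxy-6-methylhepta-1,5-dien-2-yl]-1-methyl-7-oxabicyclo[4.1.0]heptan-2-one
Conditions: second-generation Grubbs catalyst (H2IMes)(PCy3)Cl2Ru=CHPh (5 mol %), 2-methylbut-2-ene/CH2Cl2 1:1, 40 °C, sealed tube
Reagents that add atoms: 2-methylbut-2-ene, CC=C(C)C
Why: Olefin cross-metathesis in which only the monosubstituted terminal alkene engages the ruthenium carbene and excess 2-methylbut-2-ene caps it as the trisubstituted prenyl terminus, while the hindered 1,1-disubstituted alkene is a spectator and the carbinol is untouched.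

**Step 6**
Reactants: 8 (1S,4R,6S)-4-[(3S)-3-hydroxy-6-methylhepta-1,5-dien-2-yl]-1-methyl-7-oxabicyclo[4.1.0]heptan-2-one
Product: 9 (3S)-6-methyl-2-[(1S,3R,6S)-6-methyl-5-oxo-7-oxabicyclo[4.1.0]heptan-3-yl]hepta-1,5-dien-3-yl (2Z)-2-methylbut-2-enoate
Conditions: angelic acid, 2,4,6-trichlorobenzoyl chloride, Et3N, toluene, rt; then 8, 80 °C
Reagents that add atoms: angelic acid ((2Z)-2-methylbut-2-enoic acid), C/C=C(/C)C(=O)O
Why: Yamaguchi-type mixed-anhydride esterification run without a nucleophilic catalyst, so the alcohol attacks the unhindered angeloyl carbonyl and the (Z)-enoate is not isomerised to the tiglate; the carbinol configuration is retained.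

**Step 7**
Reactants: 9 (3S)-6-methyl-2-[(1S,3R,6S)-6-methyl-5-oxo-7-oxabicyclo[4.1.0]heptan-3-yl]hepta-1,5-dien-3-yl (2Z)-2-methylbut-2-enoate
Product: 11 (3S)-2-[(1S,3S,4S,6S)-4-hydroxy-6-methyl-5-oxo-7-oxabicyclo[4.1.0]heptan-3-yl]-6-methylhepta-1,5-dien-3-yl (2Z)-2-methylbut-2-enoate, via sodium enolate 10 (not isolated)
Conditions: NaN(SiMe3)2 (1.1 equiv), THF, −78 °C; 2-(phenylsulfonyl)-3-phenyloxaziridine (1.3 equiv), −78 °C; AcOH
Reagents that add atoms: 2-(phenylsulfonyl)-3-phenyloxaziridine, O=S(=O)(N1OC1c1ccccc1)c1ccccc1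
Why: Enolate hydroxylation with an N-sulfonyloxaziridine: kinetic deprotonation is possible only at C6 (C2 is quaternary) and is faster than vinylogous deprotonation of the angelate, the oxidant does not touch alkenes and traps the enolate at −78 °C before it can attack the ester, and oxygen enters on the face opposite to both the C5 side chain and the epoxide, giving the trans C6 alcohol.

**Step 8**
Reactants: 11 (3S)-2-[(1S,3S,4S,6S)-4-hydroxy-6-methyl-5-oxo-7-oxabicyclo[4.1.0]heptan-3-yl]-6-methylhepta-1,5-dien-3-yl (2Z)-2-methylbut-2-enoate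
Product: 12 (1S,3S,4S,6S)-1-methyl-4-[(3S)-6-methyl-3-{[(2Z)-2-methylbut-2-enoyl]oxy}hepta-1,5-dien-2-yl]-2-oxo-7-oxabicyclo[4.1.0]heptan-3-yl 3-methylbut-2-enoate (target, CNP0333561.1)
Conditions: 3-methylbut-2-enoyl chloride (1.5 equiv), pyridine, CH2Cl2, 0 °C to rt
Reagents that add atoms: 3-methylbut-2-enoyl chloride, CC(C)=CC(=O)Cl
Why: Acylation of the secondary α-ketol with an acid chloride in pyridine, a weak base at low temperature that avoids vinylketene-type deconjugation of the senecioyl group and epimerisation at C6 (already the more stable trans isomer); configuration is retained.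

**Compound list**

1 | (R)-(−)-carvone, (5R)-2-methyl-5-(prop-1-en-2-yl)cyclohex-2-en-1-one | C=C(C)[C@@H]1CC=C(C)C(=O)C1 | starting material
2 | (5R)-5-(3-hydroperoxyprop-1-en-2-yl)-2-methylcyclohex-2-en-1-one | C=C(COO)[C@@H]1CC=C(C)C(=O)C1 | intermediate
3 | bridged peroxy enolate, 9-methyl-5-methylidene-2,3-dioxabicyclo[4.3.1]dec-8-en-8-olate, peroxide bridge on the ring face of the side chain | C=C1COO[C@H]2C[C@@H]1CC([O-])=C2C | intermediate (not isolated)
4 | (1S,4R,6S)-4-(3-hydroxyprop-1-en-2-yl)-1-methyl-7-oxabicyclo[4.1.0]heptan-2-one, epoxide cis to the side chain | C=C(CO)[C@@H]1C[C@@H]2O[C@]2(C)C(=O)C1 | intermediate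
5 | (1S,4R,6S)-1-methyl-4-(3-oxoprop-1-en-2-yl)-7-oxabicyclo[4.1.0]heptan-2-one | C=C(C=O)[C@@H]1C[C@@H]2O[C@]2(C)C(=O)C1 | intermediate
6 | pinacol borate ester of 7 (O–B(pin) on the (S)-carbinol oxygen) | C=C([C@H](CC=C)OB1OC(C)(C)C(C)(C)O1)[C@@H]1C[C@@H]2O[C@]2(C)C(=O)C1 | intermediate (not isolated)
7 | (1S,4R,6S)-4-[(3S)-3-hydroxyhexa-1,5-dien-2-yl]-1-methyl-7-oxabicyclo[4.1.0]heptan-2-one | C=C([C@H](CC=C)O)[C@@H]1C[C@@H]2O[C@]2(C)C(=O)C1 | intermediate
8 | (1S,4R,6S)-4-[(3S)-3-hydroxy-6-methylhepta-1,5-dien-2-yl]-1-methyl-7-oxabicyclo[4.1.0]heptan-2-one | C=C([C@H](CC=C(C)C)O)[C@@H]1C[C@@H]2O[C@]2(C)C(=O)C1 | intermediate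
9 | (3S)-6-methyl-2-[(1S,3R,6S)-6-methyl-5-oxo-7-oxabicyclo[4.1.0]heptan-3-yl]hepta-1,5-dien-3-yl (2Z)-2-methylbut-2-enoate | C=C([C@H](CC=C(C)C)OC(=O)/C(C)=C\C)[C@@H]1C[C@@H]2O[C@]2(C)C(=O)C1 | intermediate
10 | sodium enolate of 9 (ring C1–O−, C1=C6) | C=C([C@H](CC=C(C)C)OC(=O)/C(C)=C\C)[C@@H]1C[C@@H]2O[C@]2(C)C([O-])=C1.[Na+] | intermediate (not isolated)
11 | (3S)-2-[(1S,3S,4S,6S)-4-hydroxy-6-methyl-5-oxo-7-oxabicyclo[4.1.0]heptan-3-yl]-6-methylhepta-1,5-dien-3-yl (2Z)-2-methylbut-2-enoate | C=C([C@H](CC=C(C)C)OC(=O)/C(C)=C\C)[C@@H]1C[C@@H]2O[C@]2(C)C(=O)[C@H]1O | intermediate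
12 | (1S,3S,4S,6S)-1-methyl-4-[(3S)-6-methyl-3-{[(2Z)-2-methylbut-2-enoyl]oxy}hepta-1,5-dien-2-yl]-2-oxo-7-oxabicyclo[4.1.0]heptan-3-yl 3-methylbut-2-enoate | C=C([C@H](CC=C(C)C)OC(=O)/C(C)=C\C)[C@@H]1C[C@@H]2O[C@]2(C)C(=O)[C@H]1OC(=O)C=C(C)C | target

**Step count and risk**

Total step count: 8. Longest linear sequence: 8 (fully linear from (R)-carvone).

Steps most likely to fail:

Step 2 (tethered epoxidation, highest risk). The intramolecular delivery may lose to intermolecular epoxidation (which gives the trans epoxide), to base-induced dehydration of the hydroperoxide to the enal, or may stall at the bridged peroxide. The fallback sets out from 1 and comes back at 4, replacing steps 1 and 2 by hydroxyl-directed epoxidation. NaBH4/CeCl3·7H2O in MeOH at −78 °C gives cis-carveol F1. t-BuOOH with catalytic VO(acac)2 in CH2Cl2 epoxidises syn to the hydroxyl to give the all-cis epoxy alcohol F2. Dess–Martin periodinane gives cis-carvone oxide F3. Catalytic SeO2 with t-BuOOH in CH2Cl2 then hydroxylates the isopropenyl methyl to give 4.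

Step 7 (late enolate hydroxylation). The sodium enolate could attack the angelate carbonyl through a six-membered transition state, open the epoxide, or scramble the (Z)-ester. The fallback sets out from 9 and comes back at 11 by a Rubottom-type route that never has a free enolate in solution. LiN(iPr)2 added to 9 with Me3SiCl already present (THF, −78 °C) gives the trimethylsilyl enol ether F4. F4 is oxidised under neutral conditions with 2-(phenylsulfonyl)-3-phenyloxaziridine in CHCl3 at 50 °C, which does not epoxidise the other alkenes. Methanolic citric acid then removes the silyl group to give 11.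

Step 1 (ene reaction of a 1,1-disubstituted alkene). The reaction may be too slow or give over-oxidation on long irradiation. The fallback sets out from 1 and comes back at 2 by an ionic route. Ene-type allylic chlorination with HOCl (Ca(OCl)2, solid CO2, CH2Cl2/H2O, 0 °C) gives 10-chlorocarvone F5. Silver-assisted substitution (AgOSO2CF3, anhydrous H2O2 in Et2O, 2,6-di-tert-butylpyridine, 0 °C, dark) then gives 2.

**Further compounds**

F1 | step 2 | (1R,5R)-2-methyl-5-(prop-1-en-2-yl)cyclohex-2-en-1-ol (cis-carveol) | C=C(C)[C@@H]1CC=C(C)[C@H](O)C1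
F2 | step 2 | (1R,2R,4S,6S)-1-methyl-4-(prop-1-en-2-yl)-7-oxabicyclo[4.1.0]heptan-2-ol (hydroxyl, epoxide and isopropenyl all cis) | C=C(C)[C@@H]1C[C@@H]2O[C@]2(C)[C@H](O)C1
F3 | step 2 | (1S,4R,6S)-1-methyl-4-(prop-1-en-2-yl)-7-oxabicyclo[4.1.0]heptan-2-one (cis-carvone oxide) | C=C(C)[C@@H]1C[C@@H]2O[C@]2(C)C(=O)C1
F4 | step 7 | trimethylsilyl enol ether of 9 (C1–OSiMe3, C1=C6) | C=C([C@H](CC=C(C)C)OC(=O)/C(C)=C\C)[C@@H]1C[C@@H]2O[C@]2(C)C(O[Si](C)(C)C)=C1
F5 | step 1 | (5R)-5-(3-chloroprop-1-en-2-yl)-2-methylcyclohex-2-en-1-one (10-chlorocarvone) | C=C(CCl)[C@@H]1CC=C(C)C(=O)C1
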